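An easy step first: these flasks differ in how substrate and reagent enter, Wednesday's also in temperature, and I take side product to need target and substrate together.

| flask | substrate | reagent | temperature | remark | time |
|---|---|---|---|---|---|
| ash | 0.010 M | 0.60 equiv | 105 °C | run made earlier |  |
| maple | 0.0067 M | 0.60 equiv | 116 °C | run made earlier |  |
| birch | 0.015 M | 0.60 equiv | 105 °C | run made earlier |  |
| Saturday's | 0.010 M (fed, over 2.5 min) | 0.600 equiv | 110 °C | all else is in the flask from the start; the feed brings no volume worth counting | 6.0 min |
| Wednesday's | 0.010 M (fed, over 2.5 min) | 0.600 equiv |  | the addition at 70 °C, then warmed to 110 °C; the feed brings no volume worth counting | 6.0 min |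
| Tuesday's | 0.010 M | 0.600 equiv (in portions, 5, over 2.5 min) | 110 °C | first portion at the start, last at 2.5 min | 6.0 min |
| Sunday's | 0.010 M | 0.600 equiv (fed, over 2.5 min) | 110 °C | all else is in the flask from the start; the feed brings no volume worth counting | 6.0 min |
| Friday's | 0.010 M | 0.600 equiv (fed, over 40 s) | 110 °C | all else is in the flask from the start; the feed brings no volume worth counting | 6.0 min |

| run | time / min | side product / % | target / % | substrate / % |
|---|---|---|---|---|
| ash | 1.33 | 2.1 | 13.0 | 84.0 |
| ash | 2.50 | 5.1 | 20.5 | 73.8 |
| ash | 4.00 | 9.7 | 24.6 | 65.5 |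
| ash | 5.00 | 12.9 | 26.8 | 60.2 |
| ash | 6.00 | 15.8 | 29.1 | 55.9 |
| maple | 0.500 | 0 | 5.0 | 93.2 |
| maple | 0.833 | 1.4 | 9.1 | 91.3 |
| maple | 1.50 | 2.9 | 12.9 | 85.3 |
| maple | 3.00 | 7.9 | 18.4 | 73.3 |
| maple | 6.00 | 19.1 | 22.8 | 58.2 |
| birch | 1.33 | 5.5 | 21.1 | 75.3 |
| birch | 2.50 | 9.3 | 27.8 | 61.9 |
| birch | 4.00 | 16.6 | 31.5 | 51.7 |
| birch | 5.00 | 20.5 | 32.2 | 46.3 |
| birch | 6.00 | 25.9 | 31.3 | 41.8 |

(readings scatter by 0.5 percentage points)

- percent here means substrate units held: one side product counts as two
- the analysis behind the earlier runs scatters by 0.5 percentage points, standard deviation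

1. the flask that comes out highest in amount of side product, in percent of the substrate charged, or "all alike" when all lie within 1.5 percentage points (Saturday's / Wednesday's / Tuesday's / Sunday's / Friday's / all alike)
2. side product at the end, in percent of the substrate charged, Saturday's
3. side product at the end, in percent of the substrate charged, Wednesday's
4. side product at the end, in percent of the substrate charged, Tuesday's
5. side product at the end, in percent of the substrate charged, Sunday's
6. side product at the end, in percent of the substrate charged, Friday's

In the ash run the side product climbs late at a steady 0.0305 /min of the charge, while target fraction times substrate fraction barely moves: 0.161 at 4.00 min, 0.163 at 6.00 min. So I freeze that product. Dividing gives 0.189 /min at 105 °C. Birch, at 1.50 times the charge, reads 1.65 times that, so I scale by charge, and maple, scaled to the ash charge, then reads 0.411 /min at 116 °C.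

Interpolating to 110 °C gives 0.269 /min: the side-product coefficient, the fraction of the charge turned to side product per minute per unit of target fraction times substrate fraction, an effective rate constant at this charge. With ash's frozen product, the rate is 0.0434 /min.

Ash's straight line, run backwards, starts at 0.820 min. I add half of any feed to that lag, and count Wednesday's cold addition as lost time. My reckoning: Friday's 21.1 %; Saturday's, Sunday's and Tuesday's, whose mean entry is the same, 17.1 %; Wednesday's 11.6 %.

The forecast names Friday's, which “makes target earliest, with substrate still plentiful”, at 20.8 %, with Saturday's 16.8 %, Tuesday's 17.3 %, Sunday's 17 % and Wednesday's 14.2 %, higher than my figure. The flasks give Friday's 20.9 %, Tuesday's 17.6 %, Sunday's 17.5 %, Saturday's 16.1 %, Wednesday's 12.7 %.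

    substrate + target → side product (k = 0.230 /M/s, Ea = 84.0 kJ/mol)
    substrate + reagent → target, rate k2*[substrate]^1.5*[reagent] (k = 4.90 /M^1.5/s, Ea = 44.0 kJ/mol)
    (constants at 110 °C)

In Wednesday's flask the cold addition made target 3.31 % but side product 0.0233 %. In Friday's flask, with target 22.6 % and substrate 69.2 % at 3.00 min, side product then rose 0.0421 /min, beside my frozen 0.0434 /min.

A neighbour, Friday's flask with 0.150 equiv of reagent instead, ends at target 7.50 %, substrate 84.6 %. At those end amounts the coefficient gives a rate of 0.0171 /min, so my estimate is 8.28 % over the time I counted for Friday's; that neighbour holds side product 7.94 %.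

The earlier runs and the new flask were generated by integration with constants of no real substance; scatter was added.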